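**Plan**

1. Atom labels: tetrahydrofuran O1, C2 (aryl), C3 (spiro), C4 (benzyl), C5; C9 = epoxide CH2; C7' = benzylic CH2. Cuts, in retrosynthetic order: the epoxide C–O bonds (back to a C3=C9 methylene); the C4–H / C3=C9 pair (back to a 2,5-dihydrofuran-3-carbaldehyde by reductive 1,3-transposition); ring bond C3–C4 (aldol condensation); O1–C5 (ether synthesis); C2–C3 (allylation of an aldehyde).
2. Enabling feature: C3 carries the one-carbon branch C9 and is bonded to C4, which lies between two CH2 groups (C5 and C7'). With C9 raised to CHO and C4 to C=O, the ring bond C3–C4 is the bond of an aldol condensation of a 3-oxa-1,6-keto-aldehyde, and both carbonyls can hide as terminal alkenes until one ozonolysis.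
3. Forward: two aryl building blocks are joined as an ether (O1–C5); ozonolysis unmasks both carbonyls; the aldol condensation closes the only carbocycle-free ring as a flat 2,5-dihydrofuran (C3=C4); tosylhydrazone reduction moves the double bond out to C3=C9 and puts H on C4; epoxidation forms the oxirane; desilylation ends the route.
4. Stereochemistry: C2 from a catalytic asymmetric allylboration; C4 from suprafacial hydrogen delivery by an allylic diazene on the ring face anti to the C2 aryl group (gives 2,4-cis); C3 from epoxidation anti to the two cis substituents.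
5. A direct 5-exo closure of the same bond onto a cinnamyl alkene (radical or metal hydride) was not chosen, because its 1,3-induction is expected to lean toward the 2,4-trans series. The helper here is the C9 oxygen, which leaves during the transposition.

Key step: step 7

Remark: (R)-TRIP is taken to deliver the allyl group to the Re face of aryl aldehydes; if the sense proves opposite, the (S)-catalyst is used. TIPS = triisopropylsilyl.

**Route**

Step 1
Reactants: 1 5-bromo-2-methoxyphenol
Product: 2 (5-bromo-2-methoxyphenoxy)triisopropylsilane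
Conditions: TIPSCl, imidazole, DMF, rt
Reagents that add atoms: chlorotriisopropylsilane, CC(C)[Si](Cl)(C(C)C)C(C)C
Why: Imidazole-promoted O-silylation of a phenol gives an aryl silyl ether that should be inert to magnesium, alkoxide, ozone, borane and peracid and falls to fluoride at the end.

Step 2
Reactants: 2 (5-bromo-2-methoxyphenoxy)triisopropylsilane; 3 3-chloro-2-(chloromethyl)prop-1-ene
Product: 5 {5-[2-(chloromethyl)prop-2-en-1-yl]-2-methoxyphenoxy}triisopropylsilane, via aryl Grignard reagent 4 (not isolated)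
Conditions: Mg, THF, reflux; then 3 (3 equiv), CuI (5 mol %), THF, −20 °C → rt
Reagents that add atoms: none
Why: Copper-catalysed allylation of an aryl Grignard reagent with a symmetrical bis-allylic chloride, in which SN2 and SN2' attack give the same product and the excess of 3 should hold the reaction at monosubstitution.

Step 3
Reactants: 6 vanillin (4-hydroxy-3-methoxybenzaldehyde)
Product: 7 3-methoxy-4-(triisopropylsilyloxy)benzaldehyde
Conditions: TIPSCl, imidazole, DMF, rt
Reagents that add atoms: chlorotriisopropylsilane, CC(C)[Si](Cl)(C(C)C)C(C)C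
Why: The same phenol silylation as in step 1, which also keeps the later p-oxybenzylic ether from opening through a quinone methide.

Step 4
Reactants: 7 3-methoxy-4-(triisopropylsilyloxy)benzaldehyde; 8 2-allyl-4,4,5,5-tetramethyl-1,3,2-dioxaborolane
Product: 10 (1R)-1-[3-methoxy-4-(triisopropylsilyloxy)phenyl]but-3-en-1-ol, via pinacol borate ester 9 (not isolated)
Conditions: (R)-TRIP [(R)-3,3'-bis(2,4,6-triisopropylphenyl)-1,1'-binaphthyl-2,2'-diyl hydrogen phosphate] (5 mol %), toluene, −30 °C; aq. NaHCO3 work-up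
Reagents that add atoms: none
Why: Chiral phosphoric acid-catalysed allylboration through a closed chair transition state should deliver the allyl group to the Re face of the aldehyde and so set C2, the only stereocentre made under reagent control.

Step 5
Reactants: 10 (1R)-1-[3-methoxy-4-(triisopropylsilyloxy)phenyl]but-3-en-1-ol; 5 {5-[2-(chloromethyl)prop-2-en-1-yl]-2-methoxyphenoxy}triisopropylsilane
Product: 12 (R)-1-[3-methoxy-4-(triisopropylsilyloxy)phenyl]but-3-en-1-yl 2-[4-methoxy-3-(triisopropylsilyloxy)benzyl]prop-2-en-1-yl ether, via sodium alkoxide 11 (not isolated)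
Conditions: NaH, THF, 0 °C; then 5, Bu4NI (cat.), 0 → 40 °C
Reagents that add atoms: none
Why: Williamson ether synthesis between the sodium alkoxide and a reactive primary allylic chloride forms the O1–C5 bond without breaking the C2–O bond, so the configuration should be kept.

Step 6
Reactants: 12 the diene ether
Product: 14 (3R)-3-[3-methoxy-4-(triisopropylsilyloxy)phenyl]-3-{3-[4-methoxy-3-(triisopropylsilyloxy)phenyl]-2-oxopropoxy}propanal, via bis-ozonide 13 (not isolated)
Conditions: O3, CH2Cl2, −78 °C (Sudan Red 7B end point); then PPh3, −78 °C → rt; crude 14 used at once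
Reagents that add atoms: ozone, [O-][O+]=O
Why: Criegee ozonolysis with reductive work-up should cleave the vinyl group to the C9 aldehyde and the 1,1-disubstituted alkene to the C4 ketone, both alkenes reacting far faster than the silylated dioxygenated arenes when the dye end point is respected.

Step 7
Reactants: 14 the keto-aldehyde
Product: 16 (2S)-2-[3-methoxy-4-(triisopropylsilyloxy)phenyl]-4-[4-methoxy-3-(triisopropylsilyloxy)benzyl]-2,5-dihydrofuran-3-carbaldehyde, via aldol adduct 15 (not isolated)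
Conditions: Bn2NH·CF3CO2H (0.3 equiv), 4 Å molecular sieves, toluene, rt → 40 °C
Reagents that add atoms: none
Why: The secondary ammonium salt should condense with the aldehyde (C9) to an enamine whose carbon C3 adds to the ketone carbon C4, and loss of water from aldol 15 through the enamine gives the conjugated, tetrasubstituted enal 16. The closest known reaction type is the amine-salt-catalysed aldol cyclodehydration of 1,6-keto-aldehydes and of 3-oxa-1,5-dialdehydes to cyclopentene- and 2,5-dihydrofuran-carbaldehydes. The ring O1–C2–C3–C4–C5 is closed in the 5-(enolexo)-exo-trig mode. No new stereocentre survives the step, because C3 and C4 end trigonal, so C2 stays the only stereocentre and the ring arises flat for the face-selective step that follows. The step needs the aldehyde, not the ketone, to act as the donor, which the much faster enamine formation of the unhindered aldehyde should secure. It also needs C2 to keep its configuration, for which the mild acid salt, the low temperature and the fast five-ring closure are relied on against β-elimination of the ring oxygen.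

Step 8
Reactants: 16 the dihydrofuran carbaldehyde
Product: 20 (2R,4R)-2-[3-methoxy-4-(triisopropylsilyloxy)phenyl]-4-[4-methoxy-3-(triisopropylsilyloxy)benzyl]-3-methylenetetrahydrofuran, via tosylhydrazone 17 (not isolated), via N-boryl tosylhydrazine 18 (not isolated), via allylic diazene 19 (not isolated)
Conditions: TsNHNH2, THF, rt; evaporate; catecholborane, CHCl3, 0 °C; then NaOAc·3H2O, 60 °C
Reagents that add atoms: none
Why: Hydride reduction of the α,β-unsaturated tosylhydrazone and loss of sulfinate give an allylic diazene that loses N2 by a retro-ene hydrogen shift (reductive 1,3-transposition), which moves the double bond to C3=C9 and should deliver hydrogen suprafacially to C4 on the ring face anti to the C2 aryl group, so that benzyl ends cis to aryl.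

Step 9
Reactants: 20 the 3-methylenetetrahydrofuran
Product: 21 (3S,4S,7S)-4-[3-methoxy-4-(triisopropylsilyloxy)phenyl]-7-[4-methoxy-3-(triisopropylsilyloxy)benzyl]-1,5-dioxaspiro[2.4]heptane
Conditions: mCPBA, NaHCO3, CH2Cl2, 0 °C
Reagents that add atoms: 3-chloroperbenzoic acid, OOC(=O)c1cccc(Cl)c1
Why: Prilezhaev epoxidation of the exocyclic 1,1-disubstituted alkene from the ring face opposite to the cis aryl and benzyl groups should place the epoxide oxygen trans to both and set C3, the buffer guarding the acid-labile product.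

Step 10
Reactants: 21 the bis-silyl spiro-epoxide
Product: 22 5-{[(3S,4S,7S)-4-(4-hydroxy-3-methoxyphenyl)-1,5-dioxaspiro[2.4]heptan-7-yl]methyl}-2-methoxyphenol
Conditions: Bu4NF, AcOH (1:1), THF, 0 °C
Reagents that add atoms: none
Why: Fluoride-mediated cleavage of the two aryl silyl ethers under acetic acid buffering should leave the spiro-epoxide and the benzylic ether untouched.

**Compound list**

1 | 5-bromo-2-methoxyphenol | COc1ccc(Br)cc1O | starting material
2 | (5-bromo-2-methoxyphenoxy)triisopropylsilane | COc1ccc(Br)cc1O[Si](C(C)C)(C(C)C)C(C)C | intermediate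
3 | 3-chloro-2-(chloromethyl)prop-1-ene | C=C(CCl)CCl | starting material
4 | [4-methoxy-3-(triisopropylsilyloxy)phenyl]magnesium bromide | COc1ccc([Mg]Br)cc1O[Si](C(C)C)(C(C)C)C(C)C | intermediate
5 | {5-[2-(chloromethyl)prop-2-en-1-yl]-2-methoxyphenoxy}triisopropylsilane | COc1ccc(CC(=C)CCl)cc1O[Si](C(C)C)(C(C)C)C(C)C | intermediate
6 | vanillin (4-hydroxy-3-methoxybenzaldehyde) | COc1cc(C=O)ccc1O | starting material
7 | 3-methoxy-4-(triisopropylsilyloxy)benzaldehyde | COc1cc(C=O)ccc1O[Si](C(C)C)(C(C)C)C(C)C | intermediate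
8 | 2-allyl-4,4,5,5-tetramethyl-1,3,2-dioxaborolane | C=CCB1OC(C)(C)C(C)(C)O1 | starting material
9 | pinacol borate ester of 10 (R at the carbinol carbon) | C=CC[C@@H](OB1OC(C)(C)C(C)(C)O1)c1ccc(O[Si](C(C)C)(C(C)C)C(C)C)c(OC)c1 | intermediate
10 | (1R)-1-[3-methoxy-4-(triisopropylsilyloxy)phenyl]but-3-en-1-ol | C=CC[C@@H](O)c1ccc(O[Si](C(C)C)(C(C)C)C(C)C)c(OC)c1 | intermediate
11 | sodium (1R)-1-[3-methoxy-4-(triisopropylsilyloxy)phenyl]but-3-en-1-olate | C=CC[C@@H]([O-])c1ccc(O[Si](C(C)C)(C(C)C)C(C)C)c(OC)c1.[Na+] | intermediate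
12 | (R)-1-[3-methoxy-4-(triisopropylsilyloxy)phenyl]but-3-en-1-yl 2-[4-methoxy-3-(triisopropylsilyloxy)benzyl]prop-2-en-1-yl ether | C=CC[C@@H](OCC(=C)Cc1ccc(OC)c(O[Si](C(C)C)(C(C)C)C(C)C)c1)c1ccc(O[Si](C(C)C)(C(C)C)C(C)C)c(OC)c1 | intermediate
13 | bis-ozonide of 12 (both C=C bonds as 1,2,4-trioxolanes; mixture of diastereomers at the ozonide carbons) | C1(C[C@@H](OCC2(Cc3ccc(OC)c(O[Si](C(C)C)(C(C)C)C(C)C)c3)OCOO2)c2ccc(O[Si](C(C)C)(C(C)C)C(C)C)c(OC)c2)OCOO1 | intermediate
14 | (3R)-3-[3-methoxy-4-(triisopropylsilyloxy)phenyl]-3-{3-[4-methoxy-3-(triisopropylsilyloxy)phenyl]-2-oxopropoxy}propanal | O=CC[C@@H](OCC(=O)Cc1ccc(OC)c(O[Si](C(C)C)(C(C)C)C(C)C)c1)c1ccc(O[Si](C(C)C)(C(C)C)C(C)C)c(OC)c1 | intermediate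
15 | (2R)-4-hydroxy-2-[3-methoxy-4-(triisopropylsilyloxy)phenyl]-4-[4-methoxy-3-(triisopropylsilyloxy)benzyl]tetrahydrofuran-3-carbaldehyde (epimers at C3 and C4) | O=CC1C(O)(Cc2ccc(OC)c(O[Si](C(C)C)(C(C)C)C(C)C)c2)CO[C@H]1c1ccc(O[Si](C(C)C)(C(C)C)C(C)C)c(OC)c1 | intermediate
16 | (2S)-2-[3-methoxy-4-(triisopropylsilyloxy)phenyl]-4-[4-methoxy-3-(triisopropylsilyloxy)benzyl]-2,5-dihydrofuran-3-carbaldehyde | O=CC1=C(Cc2ccc(OC)c(O[Si](C(C)C)(C(C)C)C(C)C)c2)CO[C@H]1c1ccc(O[Si](C(C)C)(C(C)C)C(C)C)c(OC)c1 | intermediate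
17 | (E)-4-methylbenzenesulfonohydrazone of 16 (2S) | Cc1ccc(cc1)S(=O)(=O)N/N=C/C1=C(Cc2ccc(OC)c(O[Si](C(C)C)(C(C)C)C(C)C)c2)CO[C@H]1c1ccc(O[Si](C(C)C)(C(C)C)C(C)C)c(OC)c1 | intermediate
18 | N-(1,3,2-benzodioxaborol-2-yl)-N-{[(2S)-dihydrofuran-3-yl]methyl}-N'-tosylhydrazine derived from 17 | Cc1ccc(cc1)S(=O)(=O)NN(CC1=C(Cc2ccc(OC)c(O[Si](C(C)C)(C(C)C)C(C)C)c2)CO[C@H]1c1ccc(O[Si](C(C)C)(C(C)C)C(C)C)c(OC)c1)B1Oc2ccccc2O1 | intermediate
19 | {[(2S)-2-aryl-4-benzyl-2,5-dihydrofuran-3-yl]methyl}diazene (allylic diazene, aryl and benzyl as in 16) | N=NCC1=C(Cc2ccc(OC)c(O[Si](C(C)C)(C(C)C)C(C)C)c2)CO[C@H]1c1ccc(O[Si](C(C)C)(C(C)C)C(C)C)c(OC)c1 | intermediate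
20 | (2R,4R)-2-[3-methoxy-4-(triisopropylsilyloxy)phenyl]-4-[4-methoxy-3-(triisopropylsilyloxy)benzyl]-3-methylenetetrahydrofuran (aryl and benzyl cis) | COc1ccc(C[C@H]2CO[C@@H](c3ccc(O[Si](C(C)C)(C(C)C)C(C)C)c(OC)c3)C2=C)cc1O[Si](C(C)C)(C(C)C)C(C)C | intermediate
21 | (3S,4S,7S)-4-[3-methoxy-4-(triisopropylsilyloxy)phenyl]-7-[4-methoxy-3-(triisopropylsilyloxy)benzyl]-1,5-dioxaspiro[2.4]heptane | COc1ccc(C[C@H]2CO[C@@H](c3ccc(O[Si](C(C)C)(C(C)C)C(C)C)c(OC)c3)[C@@]23CO3)cc1O[Si](C(C)C)(C(C)C)C(C)C | intermediate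
22 | 5-{[(3S,4S,7S)-4-(4-hydroxy-3-methoxyphenyl)-1,5-dioxaspiro[2.4]heptan-7-yl]methyl}-2-methoxyphenol | COc1ccc(C[C@H]2CO[C@@H](c3ccc(O)c(OC)c3)[C@@]23CO3)cc1O | target

**Count and risks**

Total steps: 10. Longest linear sequence: 8 (steps 3 to 10, from vanillin).

Step 7. What may go wrong: β-elimination of the ring oxygen (retro-oxa-Michael) from the enamine of 14 or from aldol 15 may compete with ring closure and dehydration, which erodes the configuration at C2 or fragments the chain. Closure from the ketone side (C5 onto C9) is a second leak. The fallback sets out from aldehyde 7 and comes back at enal 16, and it never passes through a β-alkoxy carbonyl compound. Trimethylsilylacetylene is added to 7 with Me2Zn and the ProPhenol ligand antipode that gives Re-face attack, to give (1S)-silylalkynol F1 (S only because of the priority change). Brief K2CO3/MeOH at 0 °C gives (1R)-alkynol F2. NaH and chloride 5 give enyne ether F3. Ring-closing enyne metathesis with the second-generation Grubbs catalyst (H2IMes)(PCy3)Cl2Ru=CHPh under ethylene in CH2Cl2 at 40 °C forms C3=C4 directly as the ring alkene of 3-vinyl-2,5-dihydrofuran F4. Dihydroxylation of the terminal vinyl group (OsO4 cat., N-methylmorpholine N-oxide) gives diol F5, and NaIO4 cleaves it to 16.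

Step 8. What may go wrong: hydrogen may be delivered to the wrong face of C4, or the hindered hydrazone may decompose without the 1,3-shift. The fallback sets out from 16 and comes back at 20, and it replaces the diazene by a metal-bound hydride. Luche reduction (NaBH4, CeCl3·7H2O, MeOH, −20 °C) gives allylic alcohol F6. Acetic formic anhydride and pyridine give allylic formate F7. Pd(OAc)2 (5 mol %) and PBu3 in THF at 40 °C form the π-allylpalladium formate, which loses CO2 and should transfer hydride to the more substituted terminus C4 from the metal-bearing face, anti to the aryl group (Tsuji–Trost-type formate hydrogenolysis).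

Step 9. What may go wrong: acid-promoted opening or rearrangement of the new 2,2-disubstituted epoxide, or oxidation of the electron-rich rings by the peracid. The fallback sets out from 20 and comes back at 21 without any peracid. Dihydroxylation (OsO4 cat., N-methylmorpholine N-oxide) from the same open face gives (2S,3S,4S)-diol F8, with the tertiary hydroxyl trans to aryl and benzyl. Selective sulfonylation of the primary hydroxyl (TsCl, Et3N, Bu2SnO cat.) gives tosylate F9. NaH in THF closes the epoxide by attack of the tertiary alkoxide on C9, with retention at C3.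

**Further compounds**

F1 | step 7 | (1S)-1-[3-methoxy-4-(triisopropylsilyloxy)phenyl]-3-(trimethylsilyl)prop-2-yn-1-ol | C[Si](C)(C)C#C[C@@H](O)c1ccc(O[Si](C(C)C)(C(C)C)C(C)C)c(OC)c1
F2 | step 7 | (1R)-1-[3-methoxy-4-(triisopropylsilyloxy)phenyl]prop-2-yn-1-ol | C#C[C@@H](O)c1ccc(O[Si](C(C)C)(C(C)C)C(C)C)c(OC)c1
F3 | step 7 | (R)-1-[3-methoxy-4-(triisopropylsilyloxy)phenyl]prop-2-yn-1-yl 2-[4-methoxy-3-(triisopropylsilyloxy)benzyl]prop-2-en-1-yl ether | C#C[C@@H](OCC(=C)Cc1ccc(OC)c(O[Si](C(C)C)(C(C)C)C(C)C)c1)c1ccc(O[Si](C(C)C)(C(C)C)C(C)C)c(OC)c1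
F4 | step 7 | (2S)-3-ethenyl-2-[3-methoxy-4-(triisopropylsilyloxy)phenyl]-4-[4-methoxy-3-(triisopropylsilyloxy)benzyl]-2,5-dihydrofuran | C=CC1=C(Cc2ccc(OC)c(O[Si](C(C)C)(C(C)C)C(C)C)c2)CO[C@H]1c1ccc(O[Si](C(C)C)(C(C)C)C(C)C)c(OC)c1
F5 | step 7 | 1-[(2S)-2-aryl-4-benzyl-2,5-dihydrofuran-3-yl]ethane-1,2-diol (aryl and benzyl as in F4; epimers at the carbinol carbon) | OCC(O)C1=C(Cc2ccc(OC)c(O[Si](C(C)C)(C(C)C)C(C)C)c2)CO[C@H]1c1ccc(O[Si](C(C)C)(C(C)C)C(C)C)c(OC)c1
F6 | step 8 | {(2S)-2-[3-methoxy-4-(triisopropylsilyloxy)phenyl]-4-[4-methoxy-3-(triisopropylsilyloxy)benzyl]-2,5-dihydrofuran-3-yl}methanol | OCC1=C(Cc2ccc(OC)c(O[Si](C(C)C)(C(C)C)C(C)C)c2)CO[C@H]1c1ccc(O[Si](C(C)C)(C(C)C)C(C)C)c(OC)c1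
F7 | step 8 | formate ester of F6 | O=COCC1=C(Cc2ccc(OC)c(O[Si](C(C)C)(C(C)C)C(C)C)c2)CO[C@H]1c1ccc(O[Si](C(C)C)(C(C)C)C(C)C)c(OC)c1
F8 | step 9 | (2S,3S,4S)-3-(hydroxymethyl)-2-[3-methoxy-4-(triisopropylsilyloxy)phenyl]-4-[4-methoxy-3-(triisopropylsilyloxy)benzyl]tetrahydrofuran-3-ol | COc1ccc(C[C@H]2CO[C@@H](c3ccc(O[Si](C(C)C)(C(C)C)C(C)C)c(OC)c3)[C@@]2(O)CO)cc1O[Si](C(C)C)(C(C)C)C(C)C
F9 | step 9 | primary 4-methylbenzenesulfonate of F8 | COc1ccc(C[C@H]2CO[C@@H](c3ccc(O[Si](C(C)C)(C(C)C)C(C)C)c(OC)c3)[C@@]2(O)COS(=O)(=O)c2ccc(C)cc2)cc1O[Si](C(C)C)(C(C)C)C(C)C
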